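**Plan**
- Feature: in the bicyclo[2.2.2]octane (ring C = C8, C9, C11, C12, C13, C14, bridged by C15–C16) C16 is α to the C15 ketone and bonded to C12, and C12 is β to oxygen-bearing C14. With C14 as a ketone and a C12=C13 double bond, C12–C16 is a Michael bond.
- Retrosynthesis: remove the C16 methylene, the acetate and the C14 hydrogen, then cut C12–C16 to a tricyclic lactone enone with an allyl β-keto ester on C8. Next cut C9–C11 and the lactone C–O (vinylogous aldol/lactonisation), then C8–C15, C8–C14, C10–C1 and C5–C4.
- Forward: ring B comes from 2-methylcyclohex-2-en-1-one; ring C and the lactone ring close in one operation; the Michael addition closes the bicyclo[2.2.2]octane.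
- Stereochemistry: C5 by a chiral copper catalyst; C10 from C5 (trans alkylation); C8 from C10 (attack anti to the axial methyl); C9 and C12 from C8 (cis ring fusion, tether); C14 by an electron-transfer reduction that gives the more stable alcohol.

Key step: step 9

Remark: atisane numbering is used for all intermediates (C20 is the methyl on C10); β is the face of ring B that carries C20, α the other face. Commercial supply of allyl 3-bromopropiolate is not assumed, so it is made in steps 4 and 5.

**Step 1**
Reactants: 1 2-methylcyclohex-2-en-1-one; 2 isopropenylmagnesium bromide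
Product: 4 (3R)-2-methyl-3-(prop-1-en-2-yl)cyclohexan-1-one (both C2 epimers), via bromomagnesium enolate 3 (not isolated)
Conditions: Cu(OSO2CF3)2 (3 mol %), chiral N-mesityl-N′-(1-hydroxy-4-methylpentan-2-yl)-4,5-dihydroimidazolium hexafluorophosphate as carbene precursor (4 mol %, the enantiomer that gives 3R), Et2O, −30 °C; aq. NH4Cl
Reagents that add atoms: none
Why: Copper-catalysed asymmetric conjugate addition of Grignard reagents to α-substituted cyclic enones with chiral N-heterocyclic carbene ligands is a known reaction type; the ligand controls the face of C5 that receives the isopropenyl group, and the C10 centre formed on protonation need not be controlled because step 2 rebuilds it.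

**Step 2**
Reactants: 4; 5 methyl acrylate
Product: 8 methyl 3-[(1S,6S)-1-methyl-2-oxo-6-(prop-1-en-2-yl)cyclohexyl]propanoate, via N-benzyl imine 6 (not isolated), via alkylated N-benzyl imine 7 (not isolated)
Conditions: BnNH2, TsOH (cat.), toluene, reflux with removal of water; 5, THF, 50 °C; 20 % aq. AcOH, rt
Reagents that add atoms: water, O
Why: The secondary enamine tautomer of a 2-methylcyclohexanone imine adds to acrylates only at the more substituted α-carbon (imine Michael reaction with aza-ene-like N–H transfer), and the acrylate should approach C10 anti to the neighbouring isopropenyl group, so that the chain ends trans and the methyl cis to it.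

**Step 3**
Reactants: 8; 9 (E)-but-2-enoyl chloride (crotonyl chloride)
Product: 10 methyl 3-[(1S,6S)-3-[(E)-but-2-enoyl]-1-methyl-2-oxo-6-(prop-1-en-2-yl)cyclohexyl]propanoate (enolised 1,3-diketone, C8 not defined)
Conditions: MgBr2·OEt2 (2.5 equiv), i-Pr2NEt (3 equiv), CH2Cl2, 0 °C → rt; aq. NH4Cl
Reagents that add atoms: none
Why: Soft enolisation with MgBr2·OEt2 and a tertiary amine followed by C-acylation with an acid chloride is a known route to 1,3-diketones (crossed Claisen-type acylation); C8 is the only enolisable α-position of 8, and no stereocentre is fixed because 10 is enolised.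

**Step 4**
Reactants: 11 propiolic acid; 12 allyl alcohol
Product: 13 allyl propiolate
Conditions: DCC, DMAP (5 mol %), CH2Cl2, −20 → 0 °C
Reagents that add atoms: none
Why: Carbodiimide (Steglich) esterification at low temperature is a usual way to esters of propiolic acid; no stereocentre is involved.

**Step 5**
Reactants: 13
Product: 14 allyl 3-bromopropiolate
Conditions: NBS, AgNO3 (10 mol %), acetone, rt
Reagents that add atoms: N-bromosuccinimide, O=C1CCC(=O)N1Br
Why: Silver-catalysed electrophilic bromination of a terminal alkyne with N-bromosuccinimide is the standard preparation of 1-bromoalkynes such as bromopropiolates, and the allyl double bond should not react.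

**Step 6**
Reactants: 10; 14
Product: 15 methyl 3-[(1S,3S,6S)-3-[3-(allyloxy)-3-oxoprop-1-yn-1-yl]-3-[(E)-but-2-enoyl]-1-methyl-2-oxo-6-(prop-1-en-2-yl)cyclohexyl]propanoate (alkynoate on C8 α, cis to the propanoate chain; crotonyl β)
Conditions: MgBr2·OEt2 (1.2 equiv), i-Pr2NEt (1.5 equiv), CH2Cl2, −40 → 0 °C
Reagents that add atoms: none
Why: C-Alkynylation of a cyclic 1,3-dicarbonyl compound by conjugate addition to a β-bromoalkynoate and loss of bromide (addition–elimination) is a known reaction type; in the magnesium diketonate the side-chain ester should bind the metal and hold the chain pseudoequatorial, so that the C10 methyl is pseudoaxial and the electrophile enters C8 on the opposite (α) face, as electrophiles enter C2 of 3-oxo steroid enolates anti to the angular methyl, which leaves the crotonyl group β.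

**Step 7**
Reactants: 15
Product: 16 methyl 3-[(1S,3S,6S)-3-[3-(allyloxy)-3-oxo-1-(pyrrolidin-1-yl)prop-1-en-1-yl]-3-[(E)-but-2-enoyl]-1-methyl-2-oxo-6-(prop-1-en-2-yl)cyclohexyl]propanoate (enamine geometry not defined)
Conditions: pyrrolidine (1.1 equiv), CH2Cl2, 0 °C
Reagents that add atoms: pyrrolidine, C1CCNC1
Why: Conjugate addition of a secondary amine to an ynoate is fast and selective for the β-carbon (C15) and gives a vinylogous carbamate, a base-stable masked β-keto ester that is neither acidic nor electrophilic; no stereocentre is formed.

**Step 8**
Reactants: 16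
Product: 18 tricyclic lactone enone with allyl 3-oxopropanoate on C8 (α), via tricyclic enaminoester lactone 17 (not isolated)
Conditions: LiN(SiMe3)2 (1.1 equiv), THF, −78 → −10 °C; then 1 M aq. HCl, THF, rt
Reagents that add atoms: water, O
Why: The crotonyl ketone has no α′-hydrogen and the C9 ketone has none at all, so the amide base can only form the γ-dienolate (intramolecular vinylogous aldol addition, 6-(enolendo)-exo-trig), whose C11 can reach the C9 carbonyl only on the β face because the crotonyl group is β on C8; this sets C9 with its alkoxide α, cis to the C10 propanoate, which it attacks to close the δ-lactone, and aqueous acid then hydrolyses the enaminoester to the β-keto ester.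

**Step 9**
Reactants: 18
Product: 19 tetracyclic 14,15-dione allyl ester (C12–C16 bond formed)
Conditions: Cs2CO3 (0.3 equiv), MeCN, 0 °C → rt; aq. NH4Cl
Reagents that add atoms: none
Why: Cs2CO3 deprotonates only the allyl β-keto ester, and its C16 carbanion, held on the α face of ring C by quaternary C8, adds to C12 of the C14 enone; protonation of the resulting C14 enolate at C13 completes an intramolecular Michael addition. The closest known reaction type is the base-mediated intramolecular Michael addition of a β-dicarbonyl compound to a cyclohexenone that closes a bicyclo[2.2.2]octanone, the second stage of double Michael annulations. The one new bond closes two six-membered rings at once, with ring C in a boat: ring C8–C15–C16–C12–C11–C9 in the 6-exo-trig mode and ring C8–C15–C16–C12–C13–C14 in the 6-endo-trig mode. C12 is set by C8, because the tethered nucleophile can reach only one face of the enone; C16 should settle as the more stable epimer through the enol and is removed in step 12. The selectivity needed is Michael addition in preference to deprotonation at C11 (which would expel the lactone carboxylate from C9) and to attack of the carbanion on the lactone carbonyl; the large acidity gap, the mild carbonate base and the removal of the product as its stabilised β-keto ester enolate should secure it.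

**Step 10**
Reactants: 19
Product: 21 14-alcohol (OH on the side of the C15–C16 bridge), via sodium enolate 20 (not isolated)
Conditions: NaH (1.05 equiv), THF, 0 °C; SmI2 (2.5 equiv), MeOH, THF, −78 → 0 °C; aq. NH4Cl
Reagents that add atoms: none
Why: The sodium enolate of the β-keto ester protects C15 and blocks retro-aldol cleavage, and electron-transfer reduction of the remaining C14 ketone with SmI2 (a dissolving-metal-type ketone reduction) should give the more stable alcohol, with oxygen on the open side facing the C15–C16 bridge and hydrogen on the side of C20, as is known for hindered ketones such as 11-oxo steroids, whereas hydride reagents would attack from the open face and give the C14 epimer.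

**Step 11**
Reactants: 21
Product: 22 14-acetate of 21
Conditions: Ac2O, pyridine, DMAP (cat.), CH2Cl2, 0 °C → rt
Reagents that add atoms: acetic anhydride, CC(=O)OC(C)=O
Why: DMAP-catalysed acetylation of a secondary alcohol proceeds with retention at C14, and capping the alcohol before the ester is cleaved removes the β-hydroxy ketone that could open by retro-aldol cleavage.

**Step 12**
Reactants: 22
Product: 24 crotobarin, via β-keto acid 23 (not isolated)
Conditions: Pd(PPh3)4 (5 mol %), morpholine (3 equiv), THF, rt; then 37 % aq. CH2O, AcOH, 40 °C
Reagents that add atoms: formaldehyde, C=O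
Why: Zerovalent palladium ionises the allyl ester to a π-allyl complex that morpholine intercepts (Tsuji–Trost deallylation), and the β-keto acid then undergoes a Mannich reaction with formaldehyde and the amine at C16 followed by decarboxylative elimination to the exocyclic enone, which also removes the C16 stereocentre.

**Compound list**
1 | 2-methylcyclohex-2-en-1-one | CC1=CCCCC1=O | starting material
2 | isopropenylmagnesium bromide | CC(=C)[Mg]Br | starting material
3 | bromomagnesium enolate of 4 | CC1=C(O[Mg]Br)CCC[C@H]1C(C)=C | intermediate
4 | (3R)-2-methyl-3-(prop-1-en-2-yl)cyclohexan-1-one (C2 epimers) | O=C1CCC[C@@H](C(=C)C)C1C | intermediate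
5 | methyl acrylate | C=CC(=O)OC | starting material
6 | N-benzyl imine of 4 | CC1C(=NCc2ccccc2)CCC[C@H]1C(C)=C | intermediate
7 | N-benzyl imine of 8 | COC(=O)CC[C@]1(C)C(=NCc2ccccc2)CCC[C@H]1C(C)=C | intermediate
8 | methyl 3-[(1S,6S)-1-methyl-2-oxo-6-(prop-1-en-2-yl)cyclohexyl]propanoate (chain trans, methyl cis to isopropenyl) | O=C1CCC[C@@H](C(=C)C)[C@]1(C)CCC(=O)OC | intermediate
9 | (E)-but-2-enoyl chloride | C/C=C/C(Cl)=O | starting material
10 | methyl 3-[(1S,6S)-3-[(E)-but-2-enoyl]-1-methyl-2-oxo-6-(prop-1-en-2-yl)cyclohexyl]propanoate (enolised, drawn as diketone, C8 not defined) | C/C=C/C(=O)C1CC[C@@H](C(=C)C)[C@](C)(CCC(=O)OC)C1=O | intermediate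
11 | propiolic acid | C#CC(=O)O | starting material
12 | allyl alcohol | C=CCO | starting material
13 | allyl propiolate | C#CC(=O)OCC=C | intermediate
14 | allyl 3-bromopropiolate | BrC#CC(=O)OCC=C | intermediate
15 | methyl 3-[(1S,3S,6S)-3-[3-(allyloxy)-3-oxoprop-1-yn-1-yl]-3-[(E)-but-2-enoyl]-1-methyl-2-oxo-6-(prop-1-en-2-yl)cyclohexyl]propanoate (alkynoate 8α, crotonyl 8β) | C=CCOC(=O)C#C[C@]1(C(=O)/C=C/C)CC[C@@H](C(=C)C)[C@](C)(CCC(=O)OC)C1=O | intermediate
16 | pyrrolidine enaminoester of 15 (C15 bears pyrrolidin-1-yl, C15=C16, geometry not defined) | C=CCOC(=O)C=C(N2CCCC2)[C@]1(C(=O)/C=C/C)CC[C@@H](C(=C)C)[C@](C)(CCC(=O)OC)C1=O | intermediate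
17 | tricyclic enaminoester lactone (as 18, with C15 as the enamine carbon of an allyl 3-(pyrrolidin-1-yl)acrylate) | C=CCOC(=O)C=C(N4CCCC4)[C@]12CC[C@@H](C(=C)C)[C@]3(C)CCC(=O)O[C@@]31CC=CC2=O | intermediate
18 | tricyclic lactone enone: allyl 3-oxopropanoate on C8 (α); ring C (C14 ketone, C12=C13) cis-fused on the β face; δ-lactone C10–C1–C2–C3(=O)–O–C9 cis-fused on the α face; 5β-isopropenyl; 10β-methyl | C=CCOC(=O)CC(=O)[C@]12CC[C@@H](C(=C)C)[C@]3(C)CCC(=O)O[C@@]31CC=CC2=O | intermediate
19 | tetracyclic 14,15-dione allyl ester (18 with C16 bonded to C12; ester on C16 drawn on the side of C11, epimerisable) | C=CCOC(=O)[C@@H]1C(=O)[C@]23CC[C@@H](C(=C)C)[C@]4(C)CCC(=O)O[C@@]42C[C@H]1CC3=O | intermediate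
20 | sodium enolate of 19 (C15–O−, C15=C16) | C=CCOC(=O)C1=C([O-])[C@]23CC[C@@H](C(=C)C)[C@]4(C)CCC(=O)O[C@@]42C[C@H]1CC3=O.[Na+] | intermediate
21 | 14-alcohol of 19 (C14–OH towards the C15–C16 bridge, C14–H towards C9/C10) | C=CCOC(=O)[C@@H]1C(=O)[C@]23CC[C@@H](C(=C)C)[C@]4(C)CCC(=O)O[C@@]42C[C@H]1C[C@@H]3O | intermediate
22 | 14-acetate of 21 | C=CCOC(=O)[C@@H]1C(=O)[C@]23CC[C@@H](C(=C)C)[C@]4(C)CCC(=O)O[C@@]42C[C@H]1C[C@@H]3OC(C)=O | intermediate
23 | β-keto acid from 22 (C16–CO2H) | OC(=O)[C@@H]1C(=O)[C@]23CC[C@@H](C(=C)C)[C@]4(C)CCC(=O)O[C@@]42C[C@H]1C[C@@H]3OC(C)=O | intermediate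
24 | crotobarin | C=C1C(=O)[C@]23CC[C@@H](C(=C)C)[C@]4(C)CCC(=O)O[C@@]42C[C@H]1C[C@@H]3OC(C)=O | target

**Step count and risks**
Total: 12 steps. Longest linear sequence: 10 steps (1, 2, 3, 6, 7, 8, 9, 10, 11, 12).

Most likely to fail, first: step 8. The γ-dienolate may not add to the crowded C9 carbonyl, the base may cleave the non-enolisable 1,3-diketone by a retro-Claisen path, or deprotonation at C11 after ring closure may expel the lactone carboxylate from C9. The fallback uses a Lewis acid instead of a base and sets out from 16. TMSOTf and Et3N should give the 2-trimethylsilyloxy-1,3-diene F1. BF3·OEt2 in CH2Cl2 at −78 °C (intramolecular vinylogous Mukaiyama aldol addition) should then give, after aqueous work-up, the hydroxy ester F2. Camphorsulfonic acid in benzene closes the lactone and dilute aqueous HCl cleaves the enamine, which returns the route to 18.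

Second: step 6. The bromoalkynoate may attack both faces of the C8 enolate (poor facial selectivity; the conformational preference of ring B that underlies the prediction is small) or the enolate oxygen. The fallback replaces substrate control by reagent control and sets out from 10. The same addition–elimination is run as a solid–liquid phase-transfer reaction (K2CO3, toluene, −20 °C) with an N-benzylcinchonidinium salt or its pseudoenantiomeric N-benzylcinchoninium salt. This type of chiral ion pair is known to fix the quaternary centre in alkynylations of cyclic β-dicarbonyl compounds; the catalyst of the matched sense is kept. The product is again 15, so no new compound arises (F0).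

Third: step 10. Electron transfer may also affect the lactone or the β-keto ester, or protonation may place hydrogen on the open face. The fallback is a kinetic hydride reduction followed by equilibration and sets out from 19. NaBH4 on the preformed sodium enolate at −40 °C should attack from the open face and give the 14-epimeric alcohol F3. Hydrogen-transfer catalysis with RuCl(CO)2(η5-C5Ph5) and KOt-Bu (cat.) in toluene should then equilibrate the carbinol centre towards the less crowded epimer 21, where the route is rejoined.

**Further compounds**
F1 | step 8 | trimethylsilyl dienol ether of 16 (C14 as C(OSiMe3)=CH–CH=CH2) | C=CCOC(=O)C=C(N2CCCC2)[C@]1(C(O[Si](C)(C)C)=CC=C)CC[C@@H](C(=C)C)[C@](C)(CCC(=O)OC)C1=O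
F2 | step 8 | hydroxy ester (ring C closed, C9–OH α, methyl propanoate open, enaminoester intact) | C=CCOC(=O)C=C(N4CCCC4)[C@]12CC[C@@H](C(=C)C)[C@](C)(CCC(=O)OC)[C@@]1(O)CC=CC2=O
F0 | step 6 | none | none
F3 | step 10 | 14-epimer of 21 (C14–OH towards C9/C10) | C=CCOC(=O)[C@@H]1C(=O)[C@]23CC[C@@H](C(=C)C)[C@]4(C)CCC(=O)O[C@@]42C[C@H]1C[C@H]3O
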